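## The problem

The target is a guaiane. Cyclopentane ring A (C1–C5) is fused through C1 and C5 to cycloheptene ring B (C5–C10 and C1), and the only ring alkene, tetrasubstituted C1=C10, sits at the fusion. C4 and C10 carry methyl groups (C15, C14) and C7 carries the isopropyl group (C11–C13). Five contiguous stereocentres, C4 to C8, must be set as 4S,5R,6R,7R,8S: the C4 hydroxyl, H5, the C6 acetate and the C7 isopropyl group lie on one face of the bicycle, the C8 angelate on the other. C6 and C7 are the natural controllers: through allylic 1,3-strain they can decide the face on which a C4=C5 alkene of a monocyclic precursor is oxidised (hence C4 and C5), and the C6 oxygen stands 1,3 to C8 and can deliver a reagent there. C8 is the awkward position, an unactivated methylene with neither a carbonyl nor an alkene beside it (the allylic methylene is C9). Three groups are fragile: the angelate isomerises to the tiglate with acid, base, nucleophiles or heat, the tertiary C4 alcohol ionises easily, and two different esters must be placed on a 1,3-diol without migration. The feature that invites a biomimetic entry is that the fifteen carbons are an unbroken farnesyl chain. C6 is the former diphosphate carbon and bears oxygen, C7 bears the isopropyl group, and C1=C10 and C4=C5 of the derived cyclodecadiene are the two internal alkenes of farnesol, facing each other for a transannular C1–C5 closure. The same atom numbers are used for the farnesyl, germacrane and guaiane stages.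

## Retrosynthesis

**15 to 14.** The acetyl C–O bond at O6 is cut last. The C6 hydroxyl is needed free until then as the director for the C8 oxidation, and an acetate would not survive the basic peroxide used there. The forward step must acetylate a hindered secondary hydroxyl in the presence of the tertiary C4 hydroxyl and an angelate.

**14 to 12 and 13.** The C8–O ester bond is cut with inversion at C8, leading to triol 12 and angelic acid 13. Any reagent tethered to O6 puts the new oxygen cis to O6, whereas the target has it trans. A Mitsunobu esterification corrects the configuration and installs the angelate in the same operation. An oxidation–reduction detour through a β-hydroxy ketone would cost three more steps and is held in reserve. The forward reaction must choose the C8 hydroxyl over the more crowded C6 hydroxyl and substitute without elimination.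

**12 to 8.** The C8–O bond is traced back to a C8–H bond. Enolate or allylic chemistry cannot reach C8 (allylic oxidation would strike C9, C2, C5 or C14), but C8 is the only reactive carbon γ to O6, the others being tertiary C11, quaternary C4 and sp2 C1. A silicon tether on O6 (9), closed to oxasilolane 10 and oxidised (11, then 12), is therefore preferred. The precursor 8 lacks one stereocentre and one oxygen. The forward step asks for silylation of one secondary C–H bond on the face of O6 and tolerance of the tetrasubstituted alkene.

**8 to 6.** The O4–Si bond is cut. The tertiary hydroxyl must be masked, because a free C4 hydroxyl would capture the Si–H tether as a cyclic 4,6-silylene. It is reached through bis-silyl ether 7 and selective methanolysis at the secondary position.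

**6 to 5.** The C1–C5 bond is cut, opening ring A and ring B into the ten-membered epoxide 5. This transannular epoxide–alkene closure produces at once the C4 carbinol, H5 and the C1=C10 alkene. The alternatives (aldol or metathesis closures of ring B) would need C4 and C5 to be set separately. The forward reaction must open the epoxide at C5 with inversion and end by loss of H1.

**5 to 4.** The two epoxide C–O bonds are removed. The C6 hydroxyl of dienol 4 has to direct the oxidant to C4=C5 and to the face syn to itself, and must leave C1=C10 alone.

**4 to 3.** The C6–C7 bond and the C6–O bond are cut, with the C11 hydrogen returned to C6. This is the reverse of a terpene-cyclase reaction on farnesyl diphosphate 3. No chemical reagent folds an achiral C15 chain into one enantiomer of an E,E-cyclodecadiene while oxidising C6 and reducing C11, so the enzyme is used for exactly this step. The precursor has no ring and no stereocentre.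

**3 to 2 to 1.** The P–O–C bond and then the C–Cl bond are cut, leading to commercial (2E,6E)-farnesol 1 by the usual chloride–diphosphate sequence. The forward steps must keep the 2E geometry and avoid allylic transposition.

## Roads not taken

**Alternative 1:** Rings A and B are cut at C1–C5 and C8–C9. This gives the open-chain dienyl sulfone A1, which carries a 2-(trimethylsilylmethyl)allyl acetate terminus. In the forward sense Pd(OAc)2 with P(O-i-Pr)3 gives zerovalent palladium, which ionises the allylic acetate. The resulting trimethylenemethane–palladium intermediate adds through C1 to C5 of the diene, and the sulfonyl-stabilised allyl anion closes from C8 onto C9 to give the hydroazulene A2.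

- Merits: both rings form in one step from an acyclic compound, the synthesis is convergent, and the sulfone is a functional handle on C8, where the chosen plan has only a C–H bond.
- Weak points: the single stereocentre of A1 (C4) must control C5 across the forming ring, and (3+2) addition across C5=C6 competes. A2 is far from the target: the C6=C7 alkene needs a net anti addition of H and OH, which no single reagent provides; the sulfone must be exchanged for oxygen and that oxygen set trans to O6; and the exocyclic methylene must be moved to C1=C10.
- Comparison: Alternative 1 needs no enzyme and no C–H oxidation, and in that respect it is the safer route. The chosen plan sets against this that C6 and C7 are fixed together in one step and C4 and C5 follow by relay, leaving one stereocentre to be made late and not three.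

**Alternative 2:** Only C8–C9 is cut. The aldehyde A3, a cyclopentane carrying an isopropenyl group on C1 and the C6–C7–C8 chain on C5, with O4 and O6 tied as an acetonide, would be closed with Me2AlCl by a type 2 carbonyl-ene reaction to the hydroazulenol A4.

- Merits: the C8 hydroxyl is created in the ring-closing step, trans to O6 as in the target, and all three oxygens are then present. Only migration of the alkene from C10=C14 to C1=C10, acetonide removal and two acylations remain. On the C8 problem this road is clearly better than the chosen plan.
- Weak points: A3 already contains five stereocentres and an epimerisable α-branched aldehyde, and it must be built by a long linear sequence. Seven-membered ene closures are slower than six-membered ones and compete with chloride capture. The acid-mediated alkene migration must spare a tertiary oxygen function.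
- Comparison: the chosen plan sets step economy against it: the whole skeleton and two stereocentres come from a commodity C15 alcohol in three steps, and four steps later four of the five stereocentres are in place.

**Alternative 3:** C1–C5 and C7–C8 are cut. The α-chloroketone A5, bearing a 3-methylfuran-2-yl terminus, is converted with base into the C5–C6–C7 oxyallyl cation, which adds across furan carbons C1 and C8 to give the oxygen-bridged tricycle A6. A reductive allylic opening of the C1–O bond would then release the C8 hydroxyl and move the alkene into C1=C10.

- Merits: a short precursor, both carbocycles in one step, the C8 oxygen and the latent C1=C10 alkene supplied by the furan, and a ketone at C6 ready for reduction. It is probably the shortest purely chemical access to the full oxygenation pattern.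
- Weak points: C4 alone must control the face of the cycloaddition, and the compact or extended transition state decides the C7 configuration. Both bridge C–O bonds are allylic, so the opening can go the wrong way. The β-alkoxy ketone is prone to elimination. The C6 ketone must be reduced to the alcohol cis to the isopropyl group. The tertiary carbinol of A5 must first be made as one enantiomer.
- Comparison: Alternative 3 avoids C–H functionalisation. The chosen plan sets against this that the absolute configuration and the C6/C7 relationship come from the catalyst and not from a diastereoselection that remains to be proven.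

Key step: step 3

Assumption: a kunzeaol-type synthase (wild type or an engineered variant) that releases the 6R,7S alcohol 4 is taken to be available; the configuration of its product is to be confirmed on the first batch before the route is continued.

## Route

Step 1
Reactants: 1 (2E,6E)-farnesol
Product: 2 (2E,6E)-farnesyl chloride
Conditions: N-chlorosuccinimide, Me2S, CH2Cl2, −40 → 0 °C
Reagents that add atoms: N-chlorosuccinimide, O=C1CCC(=O)N1Cl
Why: Corey–Kim chlorination: the alkoxysulfonium ion formed from 1 is displaced by chloride at the primary allylic carbon, without allylic transposition and with the 2E,6E geometry intact.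

Step 2
Reactants: 2 (2E,6E)-farnesyl chloride
Product: 3 (2E,6E)-farnesyl diphosphate (isolated as its tris-ammonium salt)
Conditions: (n-Bu4N)3HP2O7, MeCN, rt; Dowex 50W-X8 (ammonium form); cellulose chromatography
Reagents that add atoms: tris(tetrabutylammonium) hydrogen diphosphate, CCCC[N+](CCCC)(CCCC)CCCC.CCCC[N+](CCCC)(CCCC)CCCC.CCCC[N+](CCCC)(CCCC)CCCC.OP(=O)([O-])OP(=O)([O-])[O-]
Why: SN2 displacement of the primary allylic chloride by hydrogen diphosphate, the standard preparation of allylic diphosphates; ion exchange gives the water-soluble ammonium salt that the enzyme accepts.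

Step 3
Reactants: 3 (2E,6E)-farnesyl diphosphate
Product: 4 (6R,7S)-germacra-1(10)E,4E-dien-6-ol
Conditions: recombinant kunzeaol-type sesquiterpene synthase (class 1), MgCl2, HEPES buffer pH 7.5, dithiothreitol, 30 °C, n-pentane overlay; extraction and chromatography below 25 °C on Et3N-deactivated silica
Reagents that add atoms: water, O
Why: The enzyme binds the diphosphate through its magnesium ions and ionises the C6–O bond to the allylic farnesyl cation. The distal C7=C11 π bond attacks C6 through C7 and closes the ten-membered ring in the Markovnikov sense (exo with respect to the attacking alkene, the charge left on exocyclic C11), giving the E,E-germacradienyl cation. A 1,3-hydride shift from C6 to C11 creates the isopropyl group and a C4–C5–C6 allyl cation, which an enzyme-bound water captures at C6. The closest known reaction type is the 1,10-cyclisation, 1,3-hydride shift and hydration sequence of class 1 sesquiterpene synthases that make kunzeaol. C7 is set by the face of the distal alkene that the folded chain presents to C6, and C6 by the side of the allyl cation on which the water is held; both are controlled by the active site, the substrate being achiral. The step needs 1,10- over 1,11-closure, retention of the 2E geometry (no detour through nerolidyl diphosphate), hydride shift before deprotonation, and water capture at C6 on one face; none of this is secured by the substrate, which is why the configuration of 4 is checked. The pentane layer removes the acid- and heat-sensitive 1,5-diene from the aqueous phase as it forms.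

Step 4
Reactants: 4 (6R,7S)-germacra-1(10)E,4E-dien-6-ol
Product: 5 (4S,5S,6R,7S)-4,5-epoxygermacr-1(10)E-en-6-ol
Conditions: VO(acac)2 (cat.), t-BuOOH (decane), CH2Cl2, 0 °C; Et3N-deactivated silica
Reagents that add atoms: tert-butyl hydroperoxide, CC(C)(C)OO
Why: Vanadium-catalysed hydroxyl-directed epoxidation: only the allylic C4=C5 alkene is reached by the alkoxide-bound peroxide, so C1=C10 is spared. Oxygen is delivered from the rim of the ring in the conformer that keeps H6 in the alkene plane next to C15 (allylic 1,3-strain), that is syn to the C6 hydroxyl (threo), which sets C4 and C5; the E geometry fixes their mutual relationship.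

Step 5
Reactants: 5 (4S,5S,6R,7S)-4,5-epoxygermacr-1(10)E-en-6-ol
Product: 6 (4S,5R,6R,7S)-guai-1(10)-ene-4,6-diol
Conditions: TsOH·H2O (cat.), CH2Cl2, 0 °C
Reagents that add atoms: none
Why: Transannular epoxide–alkene cyclisation, as known for germacrene 4,5-epoxides: C1 opens the protonated epoxide at C5 with inversion (5-exo closure of ring A), the C4–O bond is kept as the tertiary alcohol, and the C10 cation loses H1 to give the most substituted alkene. C4 and C5 are thereby fixed by the epoxide, with the C4 hydroxyl and H5 cis to O6.

Step 6
Reactants: 6 (4S,5R,6R,7S)-guai-1(10)-ene-4,6-diol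
Product: 8 (4S,5R,6R,7S)-4-(trimethylsilyloxy)guai-1(10)-en-6-ol, via bis(trimethylsilyl) ether 7 (not isolated)
Conditions: TMSOTf, 2,6-lutidine, CH2Cl2, −78 → 0 °C; then K2CO3 (cat.), MeOH, 0 °C
Reagents that add atoms: trimethylsilyl trifluoromethanesulfonate, C[Si](C)(C)OS(=O)(=O)C(F)(F)F
Why: Exhaustive silylation followed by selective base-catalysed methanolysis: attack at silicon is slower for the ether of the fully substituted C4 carbinol than for the secondary C6 ether. This frees only the hydroxyl that has to carry the silicon tether and masks the tertiary hydroxyl that would otherwise consume it.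

Step 7
Reactants: 8 (4S,5R,6R,7S)-4-(trimethylsilyloxy)guai-1(10)-en-6-ol
Product: 12 (4S,5R,6R,7R,8R)-guai-1(10)-ene-4,6,8-triol, via diethylsilyl ether 9 (not isolated), via oxasilolane 10 (not isolated), via silylated 6,8-diol 11 (not isolated)
Conditions: Et2SiH2, [Ir(cod)OMe]2 (cat.), THF, rt; then [Ir(cod)OMe]2 (cat.), 3,4,7,8-tetramethyl-1,10-phenanthroline, norbornene, THF, 100 °C; then H2O2 (30% aq), KHCO3, THF/MeOH, 50 °C; then K2CO3, MeOH, rt
Reagents that add atoms: hydrogen peroxide, OO
Why: Iridium-catalysed hydroxyl-directed silylation of a secondary C–H bond γ to oxygen, then Tamao–Fleming oxidation, a known 1,3-diol synthesis. The Et2SiH group on O6 can close a five-membered oxasilolane only onto the C8 hydrogen cis to O6 (the other γ carbons are tertiary C11, quaternary C4 and sp2 C1), and the C–Si bond is oxidised with retention, so the new hydroxyl is 8R, cis to O6. The tetrasubstituted alkene is too hindered for hydrosilylation, and the final methanolysis frees the C4 hydroxyl.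

Step 8
Reactants: 12 (4S,5R,6R,7R,8R)-guai-1(10)-ene-4,6,8-triol; 13 angelic acid
Product: 14 (4S,5R,6R,7S,8S)-8-angeloyloxyguai-1(10)-ene-4,6-diol
Conditions: PPh3, DIAD, toluene, 0 °C → rt
Reagents that add atoms: none
Why: Mitsunobu esterification: the C8 hydroxyl, next to a methylene, is activated in preference to the C6 hydroxyl flanked by two methines and to the inert tertiary C4 hydroxyl, and angelate displaces it with inversion to the 8S ester, now trans to O6 and to the isopropyl group. The neutral, cold conditions leave the Z alkene of the angelate untouched.

Step 9
Reactants: 14 (4S,5R,6R,7S,8S)-8-angeloyloxyguai-1(10)-ene-4,6-diol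
Product: 15 (4S,5R,6R,7R,8S)-6-acetoxy-8-angeloyloxyguai-1(10)-en-4-ol (CNP0258590.1)
Conditions: Ac2O, pyridine, DMAP (cat.), CH2Cl2, 0 °C → rt
Reagents that add atoms: acetic anhydride, CC(=O)OC(C)=O
Why: Nucleophile-catalysed acetylation of the remaining secondary hydroxyl; the tertiary C4 hydroxyl reacts far more slowly, and the 1,3-trans arrangement of O6 and O8 prevents acyl migration.

## Compound list

1 | (2E,6E)-farnesol | CC(C)=CCC/C(C)=C/CC/C(C)=C/CO | starting material
2 | (2E,6E)-farnesyl chloride | CC(C)=CCC/C(C)=C/CC/C(C)=C/CCl | intermediate
3 | (2E,6E)-farnesyl diphosphate (tris-ammonium salt; drawn as the acid) | CC(C)=CCC/C(C)=C/CC/C(C)=C/COP(=O)(O)OP(=O)(O)O | intermediate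
4 | (6R,7S)-germacra-1(10)E,4E-dien-6-ol [(1R,2E,6E,10S)-3,7-dimethyl-10-(propan-2-yl)cyclodeca-2,6-dien-1-ol] | C/C1=C\CC/C(C)=C/[C@H](O)[C@H](C(C)C)CC1 | intermediate
5 | (4S,5S,6R,7S)-4,5-epoxygermacr-1(10)E-en-6-ol (trans epoxide, oxygen syn to the C6 hydroxyl) | C/C1=C\CC[C@]2(C)O[C@H]2[C@H](O)[C@H](C(C)C)CC1 | intermediate
6 | (4S,5R,6R,7S)-guai-1(10)-ene-4,6-diol (4-OH, H5, 6-OH and isopropyl on one face) | C1CC(C)=C2CC[C@](C)(O)[C@H]2[C@H](O)[C@@H]1C(C)C | intermediate
7 | (4S,5R,6R,7S)-4,6-bis(trimethylsilyloxy)guai-1(10)-ene (not isolated) | C1CC(C)=C2CC[C@](C)(O[Si](C)(C)C)[C@H]2[C@H](O[Si](C)(C)C)[C@@H]1C(C)C | intermediate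
8 | (4S,5R,6R,7S)-4-(trimethylsilyloxy)guai-1(10)-en-6-ol | C1CC(C)=C2CC[C@](C)(O[Si](C)(C)C)[C@H]2[C@H](O)[C@@H]1C(C)C | intermediate
9 | (4S,5R,6R,7S)-6-(diethylsilyloxy)-4-(trimethylsilyloxy)guai-1(10)-ene, Si–H ether (not isolated) | C1CC(C)=C2CC[C@](C)(O[Si](C)(C)C)[C@H]2[C@H](O[SiH](CC)CC)[C@@H]1C(C)C | intermediate
10 | oxasilolane bridging O6 and C8 through SiEt2, silicon on the face of O6, 4-trimethylsilyl ether, (4S,5R,6S,7S,8R) (not isolated) | CC[Si]3(CC)[C@@H]1CC(C)=C2CC[C@](C)(O[Si](C)(C)C)[C@H]2[C@H](O3)[C@@H]1C(C)C | intermediate
11 | (4S,5R,6R,7R,8R)-4-(trimethylsilyloxy)guai-1(10)-ene-6,8-diol (not isolated) | O[C@@H]1CC(C)=C2CC[C@](C)(O[Si](C)(C)C)[C@H]2[C@H](O)[C@@H]1C(C)C | intermediate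
12 | (4S,5R,6R,7R,8R)-guai-1(10)-ene-4,6,8-triol (8-OH cis to 6-OH) | O[C@@H]1CC(C)=C2CC[C@](C)(O)[C@H]2[C@H](O)[C@@H]1C(C)C | intermediate
13 | angelic acid [(2Z)-2-methylbut-2-enoic acid] | C/C=C(/C)C(=O)O | starting material
14 | (4S,5R,6R,7S,8S)-8-angeloyloxyguai-1(10)-ene-4,6-diol (ester trans to 6-OH) | C/C=C(/C)C(=O)O[C@H]1CC(C)=C2CC[C@](C)(O)[C@H]2[C@H](O)[C@@H]1C(C)C | intermediate
15 | (4S,5R,6R,7R,8S)-6-acetoxy-8-angeloyloxyguai-1(10)-en-4-ol | C/C=C(/C)C(=O)O[C@H]1CC(C)=C2CC[C@](C)(O)[C@H]2[C@H](OC(C)=O)[C@@H]1C(C)C | target

## Step count and risks

Total steps: 9. Longest linear sequence: 9 steps (1 to 15); angelic acid 13 is used as purchased.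

**Step 3 (key step).** The most likely failure is capture of water on the other face of the allyl cation, giving the C6 epimer, or premature deprotonation to olefins. The face of hydration depends only on where one water molecule is held in the active site, and nothing in the substrate enforces it. Fallback, setting out from 3 and returning at 4: the enzyme product (6S,7S)-germacra-1(10)E,4E-dien-6-ol F1 is oxidised with MnO2 (CH2Cl2, 0 °C) to (7S)-germacra-1(10)E,4E-dien-6-one F2. This is then reduced under reagent control with (S)-2-methyl-CBS-oxazaborolidine and catecholborane at −78 °C (Corey–Bakshi–Shibata reduction, the alkenyl group acting as the large substituent) to give 4. C7 is not touched as long as the ketone is kept away from base.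

**Step 7.** The most likely failure is slow C–H silylation of the hindered C8 methylene from a secondary silyl ether on a flexible seven-membered ring. The Si–H tether would then be lost to redistribution or to addition across C1=C10, and the electron-rich alkene could suffer in the peroxide step. Fallback, setting out from 6 and returning at 12, with no new compound: enzymatic hydroxylation of the methylene by a variant of the self-sufficient cytochrome P450 CYP102A1, chosen from a mutant panel for C8 selectivity and run in whole cells with glucose for cofactor recycling. Such enzymes hydroxylate unactivated methylene groups of sesquiterpenoids and need no protection of either hydroxyl.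

**Step 8.** The most likely failure is elimination of the activated C8 oxygen towards C9 (a diene conjugated with C1=C10) or towards C7 instead of substitution, because antiperiplanar hydrogens flank the leaving group and the nucleophile must pass the isopropyl-bearing C7. Activation of the C6 hydroxyl is a lesser risk. Fallback, setting out from 12 and returning at 14:
- the less hindered C8 hydroxyl is oxidised with catalytic TEMPO and PhI(OAc)2 to (4S,5R,6S,7S)-4,6-dihydroxyguai-1(10)-en-8-one F3;
- the ketone is reduced with Me4NBH(OAc)3 in MeCN/AcOH at −30 °C, hydride being delivered from the boron bound to O6 (Evans–Saksena anti reduction), to (4S,5R,6R,7R,8S)-guai-1(10)-ene-4,6,8-triol F4;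
- the C8 hydroxyl is esterified with the mixed anhydride of 13 and 2,4,6-trichlorobenzoyl chloride (Et3N, toluene, 80 °C, Yamaguchi conditions) to give 14.

**Step 5.** The most likely failure is interception of the C10 cation by the free C6 hydroxyl (a 6,10-ether), or loss of a proton from C9 or C14 giving alkene regioisomers, since the hydroxyl lies on the face of ring B from which the cation is accessible. Fallback, setting out from 5 and returning at 8 (steps 5 and 6 are bypassed):
- acetylation (Ac2O, pyridine) gives (4S,5S,6R,7S)-4,5-epoxygermacr-1(10)E-en-6-yl acetate F5;
- cyclisation with BF3·OEt2 in CH2Cl2 at −78 °C gives (4S,5R,6R,7S)-6-acetoxyguai-1(10)-en-4-ol F6;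
- TMSOTf and 2,6-lutidine give (4S,5R,6R,7S)-6-acetoxy-4-(trimethylsilyloxy)guai-1(10)-ene F7;
- reductive removal of the acetate with i-Bu2AlH in CH2Cl2 at −78 °C leads to 8.

The order in which the two hydroxyls appear then replaces the selective desilylation.

**Step 6.** The most likely failure is an insufficient rate difference in the methanolysis, because the secondary silyl ether is itself crowded by C5 and C7; the result would be mixtures of diol and both mono-ethers. Fallback, setting out from 6 and returning at 9, which enters step 7 at the C–H silylation stage: the secondary hydroxyl is silylated selectively with Et2SiHCl and imidazole in CH2Cl2 at −40 °C to (4S,5R,6R,7S)-6-(diethylsilyloxy)guai-1(10)-en-4-ol F8. The tertiary hydroxyl is then capped with N-(trimethylsilyl)imidazole. Selective bond formation thus replaces selective cleavage.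

## Further compounds

F1 | step 3 | (6S,7S)-germacra-1(10)E,4E-dien-6-ol | C/C1=C\CC/C(C)=C/[C@@H](O)[C@H](C(C)C)CC1
F2 | step 3 | (7S)-germacra-1(10)E,4E-dien-6-one | C/C1=C\CC/C(C)=C/C(=O)[C@H](C(C)C)CC1
F0 | step 7 | none | none
F3 | step 8 | (4S,5R,6S,7S)-4,6-dihydroxyguai-1(10)-en-8-one | O=C1CC(C)=C2CC[C@](C)(O)[C@H]2[C@H](O)[C@@H]1C(C)C
F4 | step 8 | (4S,5R,6R,7R,8S)-guai-1(10)-ene-4,6,8-triol | O[C@H]1CC(C)=C2CC[C@](C)(O)[C@H]2[C@H](O)[C@@H]1C(C)C
F5 | step 5 | (4S,5S,6R,7S)-4,5-epoxygermacr-1(10)E-en-6-yl acetate | C/C1=C\CC[C@]2(C)O[C@H]2[C@H](OC(C)=O)[C@H](C(C)C)CC1
F6 | step 5 | (4S,5R,6R,7S)-6-acetoxyguai-1(10)-en-4-ol | C1CC(C)=C2CC[C@](C)(O)[C@H]2[C@H](OC(C)=O)[C@@H]1C(C)C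
F7 | step 5 | (4S,5R,6R,7S)-6-acetoxy-4-(trimethylsilyloxy)guai-1(10)-ene | C1CC(C)=C2CC[C@](C)(O[Si](C)(C)C)[C@H]2[C@H](OC(C)=O)[C@@H]1C(C)C
F8 | step 6 | (4S,5R,6R,7S)-6-(diethylsilyloxy)guai-1(10)-en-4-ol | C1CC(C)=C2CC[C@](C)(O)[C@H]2[C@H](O[SiH](CC)CC)[C@@H]1C(C)C
A1 | alternative 1 | open-chain (5E,7E)-dienyl phenyl sulfone with a 2-(trimethylsilylmethyl)allyl acetate terminus and the (4S) triethylsilyl ether | C=C(C[Si](C)(C)C)C(OC(C)=O)CC[C@](C)(O[Si](CC)(CC)CC)/C=C/C(C(C)C)=C/S(=O)(=O)c1ccccc1
A2 | alternative 1 | 8-(phenylsulfonyl)-4-(triethylsilyloxy)guaia-6,10(14)-diene | C=C1C[C@H](S(=O)(=O)c2ccccc2)C(C(C)C)=C[C@@H]2[C@@](C)(O[Si](CC)(CC)CC)CC[C@H]12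
A3 | alternative 2 | 4,6-O-isopropylidene-4,6-dihydroxy-8,9-secoguai-9(10)-en-8-al | O=C[C@@H](C(C)C)[C@H]1OC(C)(C)O[C@@]2(C)CC[C@H](C(C)=C)[C@H]12
A4 | alternative 2 | 4,6-O-isopropylideneguai-10(14)-ene-4,6,8-triol | C=C1C[C@H](O)[C@@H](C(C)C)[C@H]2OC(C)(C)O[C@@]3(C)CC[C@H]1[C@H]23
A5 | alternative 3 | (6S)-3-chloro-2,6-dimethyl-8-(3-methylfuran-2-yl)-6-(triethylsilyloxy)octan-4-one | Cc1ccoc1CC[C@](C)(O[Si](CC)(CC)CC)CC(=O)C(Cl)C(C)C
A6 | alternative 3 | 1,8-epoxy-4-(triethylsilyloxy)guai-9-en-6-one (cyclopentane-fused 8-oxabicyclo[3.2.1]oct-6-en-3-one) | O1[C@H]2C=C(C)[C@@]13CC[C@](C)(O[Si](CC)(CC)CC)[C@H]3C(=O)[C@@H]2C(C)C
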